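It is tempting to start from rates and integrate, but I first ask whether these flasks are still moving.

| flask | L | E | Q | remark | time |
|---|---|---|---|---|---|
| south-east | 0.50 mM | 0.35 mM | 0.025 mM | run made earlier |  |
| south | 0.50 mM | 0.64 mM | 0.025 mM | run made earlier |  |
| midnight | 0.50 mM | 0.500 mM | 0.0250 mM |  | 15 min |
| summer | 0.50 mM | 0.250 mM | 0.0250 mM |  | 15 min |

| run | time / min | X / % | Z / % | L / % |
|---|---|---|---|---|
| south-east | 1.33 | 10.8 | 15.9 | 51.3 |
| south-east | 4.00 | 10.6 | 25.6 | 37.6 |
| south-east | 6.00 | 11.7 | 27.1 | 37.8 |
| south-east | 10.0 | 12.8 | 27.8 | 38.0 |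
| south | 2.50 | 11.9 | 47.4 | 15.9 |
| south | 5.00 | 10.4 | 53.9 | 9.1 |
| south | 8.00 | 12.9 | 55.2 | 8.8 |
| south | 10.0 | 11.7 | 54.9 | 6.5 |

(scatter of a reading: 1 percentage point)

- which of these holds the largest part of the L at the end of midnight (L / Z / X)
- which of these holds the largest part of the L at the end of summer (L / Z / X)
- X at the end of summer, in percent of the L charged

- given per volume of solution although it is solid: L
- on the list of suspects stand: E + X -> Z; G + E -> X; X + Q -> D; L <-> G
- at the start none of L is in solution

In the south-east run, Z moves by 0.7 percentage points between 6.00 min and 10.0 min, with readings good to 1 point. By then X and Z hold 0.342 mM of the 0.35 mM of E charged, nearly all. So E is the limiting reagent in the south-east run, and I count E instead of integrating.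

Where does added E go? From the south-east run to the south run, cE rises by 0.290 mM and cZ by 0.136 mM, which is 2.13 E per Z, and Z holds two E. X reads 12.8% and then 11.7%. The last readings leave 0.0720 mM and 0.0910 mM of E outside Z, so I carry their mean, 0.0815 mM, as the E toll: cE charged minus twice cZ at the end.

What leads? Each Z takes two E, so I divide the E above the toll by two and reckon Z at 41.9% of L in midnight and 16.9% in summer. The last readings of the two runs leave on average 36.4% of L outside Z and L, so I reckon L at 21.7% in midnight and 46.8% in summer. Z leads L in midnight, and L leads Z in summer.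

If the 0.0250 mM of Q goes through X + Q -> D, the toll leaves X in summer at 11.3%, less than Z or L there.

The forecast says Z for midnight, L for summer and 10.5% for X, below my count, with the ground “X falls slightly short of its plateau because E runs out sooner”.

    E + X → Z (k = 120 M⁻¹ s⁻¹)
    G + E → X (k = 80.0 M⁻¹ s⁻¹)
    X + Q → D (k = 1000 M⁻¹ s⁻¹)
    L ⇌ G, rate k4*(cs4 - [G]) while solid is left; crystals form when [G] > cs4 (solubility = 0.0970 mM, k = 1.30 s⁻¹)

Summer ends with X at 10.7%, L at 47.7% and Z at 17.1%, while midnight ends with Z at 41.3% and L at 21.9%. Leaving summer for ten times as long makes no difference to X: it still stands at 10.7%. The toll of summer itself comes to 0.0786 mM. With 1.2 mM of L and E as in summer, the carried toll gives cZ 0.0843 mM, or 7.03% of that L, and that flask ends at 7.14%.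

All runs come from a simulation for an exercise; noise was put on by code.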